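1. The pitfall lies in the first readings. The autumn run's 71.4 % of starting material at 0.167 d looks like heavy conversion, yet only 80.2 % of the charge had gone in, and percentages count the whole charge.

| setting | autumn | winter | noon | flask |
|---|---|---|---|---|
| starting material | 20 mM (fed, over 5.0 h) | 20 mM (fed, over 5.0 h) | 20 mM (fed, over 5.0 h) | 20 mM (fed, over 5.0 h) |
| reagent | 1 equiv | 1 equiv | 2 equiv | 1.00 equiv |
| second substrate | 0.67 equiv | 1.5 equiv | 1 equiv | 1.00 equiv |
| remark | run made earlier | run made earlier | run made earlier |  |
| time |  |  |  | 15 d |

| run | time / d | target / % | starting material / % |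
|---|---|---|---|
| autumn | 0.167 | 7.1 | 71.4 |
| autumn | 0.625 | 13.1 | 63.1 |
| autumn | 3.00 | 2.4 | 29.6 |
| autumn | 15.0 | 0.3 | 8.6 |
| winter | 0.167 | 5.5 | 72.8 |
| winter | 0.625 | 11.8 | 65.6 |
| winter | 3.00 | 2.9 | 36.0 |
| winter | 15.0 | 0 | 10.3 |
| noon | 0.167 | 12.1 | 65.2 |
| noon | 0.625 | 19.1 | 39.7 |
| noon | 3.00 | 0.3 | 4.8 |
| noon | 15.0 | 0.1 | 0 |

(standard deviation of a reading: 0.5 percentage points)

- percentages count the whole charge, also what has not yet gone in

1. the best time, 15 d at the latest, for target
2. the amount of target, in percent of the starting material charged, at that time

2. The starting rate. I took the amount present over that time as half the reading on average. The pseudo-first-order constant of starting material was then 1.47 d⁻¹ in autumn and 1.21 d⁻¹ in winter. The flask's second substrate lies between those runs, so I used their mean, s₀ = 1.34 d⁻¹. Noon, with 2 equiv of reagent, gave 2.75 d⁻¹, twice s₀, so I let the constant follow the reagent.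

3. The slowing. Between the first two readings, autumn and winter consumed starting material at a mean fractional rate of 0.602 d⁻¹. That is s₀ times a factor g = 0.450, whose logarithm is −0.347. Starting material present, averaging 68.2 %, contributes −0.166. I assigned the remaining −0.181, a factor 0.659, to the fall in reagent.

4. The loss. I counted whatever had left starting material without being target as lost target. Its growth over that interval, divided by mean target, gave λ = 5.01 d⁻¹, the autumn and winter mean.

5. The rule. At the best time, making equals loss, so target is D·g, where D = s₀/λ is the making-to-loss ratio, 0.267. This gave me 12.0 % near 0.396 d, the middle of the interval.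

6. The forecast, which “puts the maximum shortly after the feed”, gave 14.2 % at 0.42 d, above my peak.

The flask reached 14.1 % at 0.412 d.

    target → over-reaction product (k = 0.160 h⁻¹)
    second substrate + reagent ⇌ second product (K = 130 L mol⁻¹, k = 1.10 L mol⁻¹ h⁻¹)
    second substrate ⇌ dormant form (K = 0.710, k = 0.0140 h⁻¹)
    starting material + reagent ⇌ target (K = 80.0 L mol⁻¹, k = 3.20 L mol⁻¹ h⁻¹)
    2 second substrate → self-condensation product (k = 0.800 L mol⁻¹ h⁻¹)

At that time the flask held 73.1 % of its starting material and 60.2 % of its reagent; D times these two shares is 11.8 %, below the flask's best. In the neighbouring flask with 0.400 equiv of reagent, D, which I let follow the reagent, is lower by 0.398 decades, and that neighbour's best, 6.23 %, lies 0.355 decades below the flask's.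

The readings come from a simulation with constants of no real substance, noise included.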